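**Retrosynthetic overview**
1. Ring A is closed last: ionisation of tertiary alcohol 15 gives the C18 cation, the C9=C10 olefin captures it and H9 is lost (the presumed final biosynthetic C–C bond).
2. 15 comes from dioxane vinyl triflate 13 and ring-B diene 5 by hydroboration/B-alkyl Suzuki coupling (C10–C11); the hydroboration sets C12 cis to C17.
3. 13 comes from hydroperoxide 12 by 6-exo peroxy-Michael addition to the 2-enoate (the presumed biosynthetic dioxane closure); 12 derives from pseudoionone, methyl methacrylate and O2.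
4. 5 comes from (S)-α-terpineol by singlet-oxygen ene reaction, oxidative transposition and methylenation.
5. Ring order: 1,2-dioxane (step 7), then ring A (step 9); ring B is taken from the chiral pool.

Assumption (presumed biosynthesis): a linear norsesterterpenoid acid closes the dioxane by conjugate addition of a C6 hydroperoxide to the 2-enoate, and closes the carbobicycle through an α-terpinyl-type C18 cation that is trapped by the C9=C10 olefin and loses H9; atom numbers follow the acid chain (C1 = ester carbon, C12/C17 = ring-fusion carbons).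

**Step 1**
Reactants: 1 (S)-α-terpineol
Product: 3 (4S)-4-(2-hydroxypropan-2-yl)-1-methylcyclohex-2-en-1-ol (both C1 epimers), via allylic hydroperoxide 2 (not isolated)
Conditions: O2, tetraphenylporphyrin (cat.), hν, CH2Cl2, 0 °C; then PPh3; the tertiary allylic diol is separated from the regioisomeric ene products
Reagents that add atoms: dioxygen, O=O
Why: Schenck ene reaction of singlet oxygen at the ring alkene (O to the methyl-bearing carbon, C=C shifts to C2=C3) followed by phosphine reduction of the hydroperoxide; the C4 stereocentre of 1 is untouched and the new C1 centre, formed as both epimers, is erased in step 2.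

**Step 2**
Reactants: 3 (4S)-4-(2-hydroxypropan-2-yl)-1-methylcyclohex-2-en-1-ol
Product: 4 (6R)-6-(2-hydroxypropan-2-yl)-3-methylcyclohex-2-en-1-one
Conditions: pyridinium chlorochromate [C5H5NH][CrO3Cl], NaOAc, 4 Å MS, CH2Cl2, rt
Reagents that add atoms: pyridinium chlorochromate, [O-][Cr](=O)(=O)Cl.c1cc[nH+]cc1
Why: Dauben–Babler oxidative 1,3-transposition, in which the tertiary allylic chromate ester undergoes a [3,3] shift and the transposed secondary chromate is oxidised to the enone; both C1 epimers converge, the saturated tertiary alcohol cannot be oxidised, and the stereocentre inherited from 1 is not enolised under buffered conditions.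

**Step 3**
Reactants: 4 (6R)-6-(2-hydroxypropan-2-yl)-3-methylcyclohex-2-en-1-one
Product: 5 2-[(1S)-4-methyl-2-methylidenecyclohex-3-en-1-yl]propan-2-ol
Conditions: Tebbe reagent Cp2Ti(μ-Cl)(μ-CH2)AlMe2 (2.5 equiv), pyridine, THF–toluene, −40 → 0 °C
Reagents that add atoms: Tebbe reagent, C[Al-]1(C)C[Ti](C2C=CC=C2)(C2C=CC=C2)[Cl+]1
Why: Tebbe carbonyl methylenation via the titanium methylidene, chosen because it is non-basic, so the enolisable α-stereocentre and the retro-aldol-prone β-hydroxy ketone survive; no new stereocentre is formed.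

**Step 4**
Reactants: 6 (3E,5E)-pseudoionone
Product: 8 (2Z,5E)-6,10-dimethylundeca-2,5,9-trien-2-yl trifluoromethanesulfonate, via lithium enolate 7 (not isolated)
Conditions: LiBH(s-Bu)3, THF, −78 °C; then PhNTf2, −78 °C → rt
Reagents that add atoms: N-phenylbis(trifluoromethanesulfonimide), O=S(=O)(N(c1ccccc1)S(=O)(=O)C(F)(F)F)C(F)(F)F
Why: Reductive enol triflation, in which 1,4-hydride delivery from the hindered borohydride to the s-cis enone gives the C2–C3 enolate regiospecifically and O-sulfonylation traps it; this fixes the position of the future C9=C10 olefin and its coupling handle, creates no stereocentre, and the olefin geometries are irrelevant later.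

**Step 5**
Reactants: 8 (2Z,5E)-6,10-dimethylundeca-2,5,9-trien-2-yl trifluoromethanesulfonate, 9 methyl methacrylate
Product: 10 methyl (2E,6E,9Z)-2,6-dimethyl-10-(trifluoromethanesulfonyloxy)undeca-2,6,9-trienoate
Conditions: second-generation Hoveyda–Grubbs catalyst RuCl2(H2IMes)(=CH-C6H4-2-OiPr) (5 mol %), methyl methacrylate (excess), CH2Cl2, 40 °C
Reagents that add atoms: none
Why: Olefin cross-metathesis at the unhindered isopropylidene terminus (the enol triflate and the internal trisubstituted alkene do not engage) gives the thermodynamically favoured (E)-2-methyl-2-enoate that serves as the Michael acceptor.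

**Step 6**
Reactants: 10 methyl (2E,6E,9Z)-2,6-dimethyl-10-(trifluoromethanesulfonyloxy)undeca-2,6,9-trienoate
Product: 11 methyl (2E,9Z)-2,6-dimethyl-6-[(triethylsilyl)peroxy]-10-(trifluoromethanesulfonyloxy)undeca-2,9-dienoate (racemic at C6)
Conditions: Co(acac)2 (10 mol %), O2 (1 atm), Et3SiH (limiting), 1,2-dichloroethane, rt
Reagents that add atoms: dioxygen, O=O; triethylsilane, CC[SiH](CC)CC
Why: Mukaiyama–Isayama hydroperoxysilylation, in which hydrogen-atom transfer from the cobalt hydride to the only electron-rich alkene gives the tertiary C6 radical that is trapped by O2 and silylated; the enoate and the enol triflate are electron-poor and react more slowly; C6 is formed racemic and is sorted out in step 7.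

**Step 7**
Reactants: 11 methyl (2E,9Z)-2,6-dimethyl-6-[(triethylsilyl)peroxy]-10-(trifluoromethanesulfonyloxy)undeca-2,9-dienoate
Product: 13 methyl (2R)-2-[(3R,6R)-6-methyl-6-[(3Z)-4-(trifluoromethanesulfonyloxy)pent-3-en-1-yl]-1,2-dioxan-3-yl]propanoate, via hydroperoxide 12 (not isolated)
Conditions: HCl (cat.), MeOH, 0 °C; solvent switch; chiral bifunctional iminophosphorane–thiourea organocatalyst (10 mol %), toluene, −20 °C; silica-gel separation of the C6-epimeric dioxane
Reagents that add atoms: none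
Why: Proposed new method: desilylation frees tertiary hydroperoxide 12, whose peroxide anion, ion-paired with the chiral iminophosphoranium, adds 6-exo-trig to one face of the thiourea-bound (E)-enoate and sets C3 as R for both enantiomers of racemic 12; the ester enolate is then protonated anti to C4 in the A1,3-minimised conformer to give the 2,3-anti (2R) centre; the (3R,6R) and (3R,6S) dioxanes are diastereomers and the wanted (6R) isomer is separated, so C6 is fixed by separation and not by induction (at most half of the material); the closest known reaction types are the amine-promoted hydroperoxide oxa-Michael cyclisation to 1,2-dioxanes and the iminophosphorane-catalysed enantioselective intramolecular oxa-Michael addition of alcohols to unactivated enoates.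

**Step 8**
Reactants: 5 2-[(1S)-4-methyl-2-methylidenecyclohex-3-en-1-yl]propan-2-ol, 13 methyl (2R)-2-[(3R,6R)-6-methyl-6-[(3Z)-4-(trifluoromethanesulfonyloxy)pent-3-en-1-yl]-1,2-dioxan-3-yl]propanoate
Product: 15 methyl (2R)-2-[(3R,6R)-6-[(3Z)-5-[(1R,6S)-6-(2-hydroxypropan-2-yl)-3-methylcyclohex-2-en-1-yl]-4-methylpent-3-en-1-yl]-6-methyl-1,2-dioxan-3-yl]propanoate, via alkylborane 14 (not isolated)
Conditions: 9-BBN (1.3 equiv), THF, 0 °C → rt; then 13, PdCl2(dppf) (5 mol %), aq. K3PO4, THF–DMF, rt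
Reagents that add atoms: none
Why: Hydroboration followed by B-alkyl Suzuki–Miyaura coupling, in which 9-BBN puts boron on the exocyclic CH2 and hydrogen on C12 from the face opposite the bulky hydroxy-isopropyl group on the neighbouring carbon, setting C12 as R with the new CH2 cis to the C17–C18 bond, and the alkylborane then couples with the vinyl triflate with retention; the tertiary alcohol reacts only slowly with 9-BBN, and the dialkyl peroxide is expected to survive zerovalent palladium and mild base (untested on this substrate).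

**Step 9**
Reactants: 15 methyl (2R)-2-[(3R,6R)-6-[(3Z)-5-[(1R,6S)-6-(2-hydroxypropan-2-yl)-3-methylcyclohex-2-en-1-yl]-4-methylpent-3-en-1-yl]-6-methyl-1,2-dioxan-3-yl]propanoate
Product: 16 methyl (2R)-2-[(3R,6R)-6-methyl-6-{2-[(4aR,8aS)-1,1,3,6-tetramethyl-1,4,4a,7,8,8a-hexahydronaphthalen-2-yl]ethyl}-1,2-dioxan-3-yl]propanoate
Conditions: BF3·OEt2 (1.5 equiv), CH2Cl2, −78 → −30 °C
Reagents that add atoms: none
Why: Cation–olefin cyclisation, in which ionisation of the tertiary alcohol gives the α-terpinyl-type C18 cation, the cis-disposed C9=C10 olefin captures it 6-endo, and E1 loss of H9 under the equilibrating acid gives the tetrasubstituted alkene; no stereocentre is created, and the cis ring fusion follows from C12/C17 of 15.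

**Compound list**
1 | (S)-(−)-α-terpineol, 2-[(1S)-4-methylcyclohex-3-en-1-yl]propan-2-ol | CC1=CC[C@H](CC1)C(C)(C)O | starting material
2 | 2-[(1S)-4-hydroperoxy-4-methylcyclohex-2-en-1-yl]propan-2-ol (both C4 epimers; not isolated) | CC1(OO)CC[C@@H](C=C1)C(C)(C)O | intermediate
3 | (4S)-4-(2-hydroxypropan-2-yl)-1-methylcyclohex-2-en-1-ol (both C1 epimers) | CC1(O)CC[C@@H](C=C1)C(C)(C)O | intermediate
4 | (6R)-6-(2-hydroxypropan-2-yl)-3-methylcyclohex-2-en-1-one | O=C1C=C(C)CC[C@@H]1C(C)(C)O | intermediate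
5 | 2-[(1S)-4-methyl-2-methylidenecyclohex-3-en-1-yl]propan-2-ol | C=C1C=C(C)CC[C@@H]1C(C)(C)O | intermediate
6 | pseudoionone, (3E,5E)-6,10-dimethylundeca-3,5,9-trien-2-one (the commercial 5E/5Z mixture serves equally, that double bond is consumed in step 6) | CC(=O)/C=C/C=C(\C)CCC=C(C)C | starting material
7 | lithium (2Z,5E)-6,10-dimethylundeca-2,5,9-trien-2-olate (not isolated) | [Li+].C/C([O-])=C/C/C=C(\C)CCC=C(C)C | intermediate
8 | (2Z,5E)-6,10-dimethylundeca-2,5,9-trien-2-yl trifluoromethanesulfonate | C/C(OS(=O)(=O)C(F)(F)F)=C/C/C=C(\C)CCC=C(C)C | intermediate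
9 | methyl methacrylate | COC(=O)C(C)=C | starting material
10 | methyl (2E,6E,9Z)-2,6-dimethyl-10-(trifluoromethanesulfonyloxy)undeca-2,6,9-trienoate | COC(=O)/C(C)=C/CC/C(C)=C/C/C=C(/C)OS(=O)(=O)C(F)(F)F | intermediate
11 | methyl (2E,9Z)-2,6-dimethyl-6-[(triethylsilyl)peroxy]-10-(trifluoromethanesulfonyloxy)undeca-2,9-dienoate (racemic at C6) | COC(=O)/C(C)=C/CCC(C)(OO[Si](CC)(CC)CC)CC/C=C(/C)OS(=O)(=O)C(F)(F)F | intermediate
12 | methyl (2E,9Z)-6-hydroperoxy-2,6-dimethyl-10-(trifluoromethanesulfonyloxy)undeca-2,9-dienoate (racemic; not isolated) | COC(=O)/C(C)=C/CCC(C)(OO)CC/C=C(/C)OS(=O)(=O)C(F)(F)F | intermediate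
13 | methyl (2R)-2-[(3R,6R)-6-methyl-6-[(3Z)-4-(trifluoromethanesulfonyloxy)pent-3-en-1-yl]-1,2-dioxan-3-yl]propanoate | COC(=O)[C@H](C)[C@H]1CC[C@@](C)(CC/C=C(/C)OS(=O)(=O)C(F)(F)F)OO1 | intermediate
14 | 2-[(1S,2R)-2-(9-borabicyclo[3.3.1]nonan-9-ylmethyl)-4-methylcyclohex-3-en-1-yl]propan-2-ol (not isolated) | C([C@@H]1C=C(C)CC[C@@H]1C(C)(C)O)B1C2CCCC1CCC2 | intermediate
15 | methyl (2R)-2-[(3R,6R)-6-[(3Z)-5-[(1R,6S)-6-(2-hydroxypropan-2-yl)-3-methylcyclohex-2-en-1-yl]-4-methylpent-3-en-1-yl]-6-methyl-1,2-dioxan-3-yl]propanoate | COC(=O)[C@H](C)[C@H]1CC[C@@](C)(CC/C=C(/C)C[C@@H]2C=C(C)CC[C@@H]2C(C)(C)O)OO1 | intermediate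
16 | methyl (2R)-2-[(3R,6R)-6-methyl-6-{2-[(4aR,8aS)-1,1,3,6-tetramethyl-1,4,4a,7,8,8a-hexahydronaphthalen-2-yl]ethyl}-1,2-dioxan-3-yl]propanoate | COC(=O)[C@H](C)[C@H]1CC[C@@](C)(CCC2=C(C)C[C@@H]3C=C(C)CC[C@@H]3C2(C)C)OO1 | target

**Step count and risks**
Total step count: 9. Longest linear sequence: 6 steps (6 → 8 → 10 → 11 → 13 → 15 → 16, steps 4–9); the ring-B branch is 3 steps (1 → 5).

The three steps most likely to fail:

Step 7. The catalyst-controlled peroxy-Michael addition is without direct precedent, the α-methyl enoate is a weak acceptor, and C6 is only sorted by separation. The fallback leaves the route at 8 and returns at 13; it changes the acceptor to an enal and the activation to covalent iminium catalysis, which is closer to known asymmetric peroxidations. Cross-metathesis of 8 with methacrolein (same ruthenium catalyst as step 5) gives (2Z,5E,9E)-6,10-dimethyl-11-oxoundeca-2,5,9-trien-2-yl trifluoromethanesulfonate F1. Co(acac)2/O2/Et3SiH then gives (2Z,9E)-6,10-dimethyl-11-oxo-6-[(triethylsilyl)peroxy]undeca-2,9-dien-2-yl trifluoromethanesulfonate F2. Acidic methanol frees (2Z,9E)-6-hydroperoxy-6,10-dimethyl-11-oxoundeca-2,9-dien-2-yl trifluoromethanesulfonate F3, which is cyclised with a cinchona-derived primary amine salt (9-amino-9-deoxy-epi-quinidine or 9-amino-9-deoxy-epi-quinine, whichever pseudoenantiomer delivers the drawn C3 configuration; CF3CO2H) through the iminium ion. The product, after separation of the C6 epimer, is (2R)-2-[(3R,6R)-6-methyl-6-[(3Z)-4-(trifluoromethanesulfonyloxy)pent-3-en-1-yl]-1,2-dioxan-3-yl]propanal F4. Pinnick oxidation (NaClO2, NaH2PO4, 2-methylbut-2-ene) gives (2R)-2-[(3R,6R)-6-methyl-6-[(3Z)-4-(trifluoromethanesulfonyloxy)pent-3-en-1-yl]-1,2-dioxan-3-yl]propanoic acid F5, and Me3SiCHN2 returns 13.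

Step 9. The Lewis acid may open or rearrange the tertiary peroxide, and the C18 cation may eliminate or shift hydride instead of cyclising. The fallback leaves the route at 5 (as alkylborane 14) and at 8 and returns at 16; it closes ring A before any peroxide is present. Suzuki coupling of 14 with 8 under the step 8 conditions gives 2-[(1S,2R)-4-methyl-2-[(2Z,5E)-2,6,10-trimethylundeca-2,5,9-trien-1-yl]cyclohex-3-en-1-yl]propan-2-ol F6. Buffered ionisation (BF3·OEt2, 2,6-di-tert-butylpyridine, −78 °C) gives (4aR,8aS)-2-[(2E)-3,7-dimethylocta-2,6-dien-1-yl]-1,1,3,6-tetramethyl-1,4,4a,7,8,8a-hexahydronaphthalene F7. Cross-metathesis with 9 gives methyl (2E,6E)-2,6-dimethyl-8-[(4aR,8aS)-1,1,3,6-tetramethyl-1,4,4a,7,8,8a-hexahydronaphthalen-2-yl]octa-2,6-dienoate F8. Co(acac)2/O2/Et3SiH gives methyl (2E)-2,6-dimethyl-8-[(4aR,8aS)-1,1,3,6-tetramethyl-1,4,4a,7,8,8a-hexahydronaphthalen-2-yl]-6-[(triethylsilyl)peroxy]oct-2-enoate F9; here the acyclic trisubstituted alkene must outcompete the ring alkene, which is the price of this order. Desilylation to methyl (2E)-6-hydroperoxy-2,6-dimethyl-8-[(4aR,8aS)-1,1,3,6-tetramethyl-1,4,4a,7,8,8a-hexahydronaphthalen-2-yl]oct-2-enoate F10 and the step 7 cyclisation, with removal of the C6 epimer, give 16.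

Step 8. The palladium/borane/base coupling may damage the dioxane or the β-peroxy ester. The fallback leaves the route at 5 (as alkylborane 14) and at 13 and returns at 15; it makes the C9=C10 bond by metathesis, which is known to tolerate dialkyl peroxides. Suzuki coupling of 14 with 2-bromopropene gives 2-[(1S,2R)-4-methyl-2-(2-methylprop-2-en-1-yl)cyclohex-3-en-1-yl]propan-2-ol F11. Ozonolysis of 13 (O3, CH2Cl2, −78 °C) gives the ozonide methyl (2R)-2-[(3R,6S)-6-methyl-6-{2-[5-methyl-5-(trifluoromethanesulfonyloxy)-1,2,4-trioxolan-3-yl]ethyl}-1,2-dioxan-3-yl]propanoate F12, which Me2S reduces to methyl (2R)-2-[(3R,6S)-6-methyl-6-(3-oxopropyl)-1,2-dioxan-3-yl]propanoate F13. Wittig methylenation (Ph3P=CH2, −78 °C) gives methyl (2R)-2-[(3R,6R)-6-(but-3-en-1-yl)-6-methyl-1,2-dioxan-3-yl]propanoate F14. Cross-metathesis of F11 with F14 (same ruthenium catalyst as step 5) gives 15 together with its olefin isomer methyl (2R)-2-[(3R,6R)-6-[(3E)-5-[(1R,6S)-6-(2-hydroxypropan-2-yl)-3-methylcyclohex-2-en-1-yl]-4-methylpent-3-en-1-yl]-6-methyl-1,2-dioxan-3-yl]propanoate F15; both converge on 16 in step 9 because the C9=C10 geometry is erased there.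

**Further compounds**
F1 | step 7 | (2Z,5E,9E)-6,10-dimethyl-11-oxoundeca-2,5,9-trien-2-yl trifluoromethanesulfonate | O=C/C(C)=C/CC/C(C)=C/C/C=C(/C)OS(=O)(=O)C(F)(F)F
F2 | step 7 | (2Z,9E)-6,10-dimethyl-11-oxo-6-[(triethylsilyl)peroxy]undeca-2,9-dien-2-yl trifluoromethanesulfonate | O=C/C(C)=C/CCC(C)(OO[Si](CC)(CC)CC)CC/C=C(/C)OS(=O)(=O)C(F)(F)F
F3 | step 7 | (2Z,9E)-6-hydroperoxy-6,10-dimethyl-11-oxoundeca-2,9-dien-2-yl trifluoromethanesulfonate | O=C/C(C)=C/CCC(C)(OO)CC/C=C(/C)OS(=O)(=O)C(F)(F)F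
F4 | step 7 | (2R)-2-[(3R,6R)-6-methyl-6-[(3Z)-4-(trifluoromethanesulfonyloxy)pent-3-en-1-yl]-1,2-dioxan-3-yl]propanal | O=C[C@H](C)[C@H]1CC[C@@](C)(CC/C=C(/C)OS(=O)(=O)C(F)(F)F)OO1
F5 | step 7 | (2R)-2-[(3R,6R)-6-methyl-6-[(3Z)-4-(trifluoromethanesulfonyloxy)pent-3-en-1-yl]-1,2-dioxan-3-yl]propanoic acid | OC(=O)[C@H](C)[C@H]1CC[C@@](C)(CC/C=C(/C)OS(=O)(=O)C(F)(F)F)OO1
F6 | step 9 | 2-[(1S,2R)-4-methyl-2-[(2Z,5E)-2,6,10-trimethylundeca-2,5,9-trien-1-yl]cyclohex-3-en-1-yl]propan-2-ol | CC(C)=CCC/C(C)=C/C/C=C(/C)C[C@@H]1C=C(C)CC[C@@H]1C(C)(C)O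
F7 | step 9 | (4aR,8aS)-2-[(2E)-3,7-dimethylocta-2,6-dien-1-yl]-1,1,3,6-tetramethyl-1,4,4a,7,8,8a-hexahydronaphthalene | CC(C)=CCC/C(C)=C/CC1=C(C)C[C@@H]2C=C(C)CC[C@@H]2C1(C)C
F8 | step 9 | methyl (2E,6E)-2,6-dimethyl-8-[(4aR,8aS)-1,1,3,6-tetramethyl-1,4,4a,7,8,8a-hexahydronaphthalen-2-yl]octa-2,6-dienoate | COC(=O)/C(C)=C/CC/C(C)=C/CC1=C(C)C[C@@H]2C=C(C)CC[C@@H]2C1(C)C
F9 | step 9 | methyl (2E)-2,6-dimethyl-8-[(4aR,8aS)-1,1,3,6-tetramethyl-1,4,4a,7,8,8a-hexahydronaphthalen-2-yl]-6-[(triethylsilyl)peroxy]oct-2-enoate (both C6 epimers) | COC(=O)/C(C)=C/CCC(C)(OO[Si](CC)(CC)CC)CCC1=C(C)C[C@@H]2C=C(C)CC[C@@H]2C1(C)C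
F10 | step 9 | methyl (2E)-6-hydroperoxy-2,6-dimethyl-8-[(4aR,8aS)-1,1,3,6-tetramethyl-1,4,4a,7,8,8a-hexahydronaphthalen-2-yl]oct-2-enoate (both C6 epimers) | COC(=O)/C(C)=C/CCC(C)(OO)CCC1=C(C)C[C@@H]2C=C(C)CC[C@@H]2C1(C)C
F11 | step 8 | 2-[(1S,2R)-4-methyl-2-(2-methylprop-2-en-1-yl)cyclohex-3-en-1-yl]propan-2-ol | CC(=C)C[C@@H]1C=C(C)CC[C@@H]1C(C)(C)O
F12 | step 8 | methyl (2R)-2-[(3R,6S)-6-methyl-6-{2-[5-methyl-5-(trifluoromethanesulfonyloxy)-1,2,4-trioxolan-3-yl]ethyl}-1,2-dioxan-3-yl]propanoate | COC(=O)[C@H](C)[C@H]1CC[C@@](C)(CCC2OOC(C)(OS(=O)(=O)C(F)(F)F)O2)OO1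
F13 | step 8 | methyl (2R)-2-[(3R,6S)-6-methyl-6-(3-oxopropyl)-1,2-dioxan-3-yl]propanoate | COC(=O)[C@H](C)[C@H]1CC[C@@](C)(CCC=O)OO1
F14 | step 8 | methyl (2R)-2-[(3R,6R)-6-(but-3-en-1-yl)-6-methyl-1,2-dioxan-3-yl]propanoate | COC(=O)[C@H](C)[C@H]1CC[C@@](C)(CCC=C)OO1
F15 | step 8 | methyl (2R)-2-[(3R,6R)-6-[(3E)-5-[(1R,6S)-6-(2-hydroxypropan-2-yl)-3-methylcyclohex-2-en-1-yl]-4-methylpent-3-en-1-yl]-6-methyl-1,2-dioxan-3-yl]propanoate | COC(=O)[C@H](C)[C@H]1CC[C@@](C)(CC/C=C(\C)C[C@@H]2C=C(C)CC[C@@H]2C(C)(C)O)OO1
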